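**Plan**

- Retrosynthetic cuts, in order: the eleven O–benzyl bonds; the helper C4–O bond of the lower unit; C2–C3 and C4–C4a of the lower pyran ring together, as a formal [4+2] of an O-aryl oxocarbenium ion with a (Z)-2-silyloxyvinyl gallate that brings the ester with it; the acetal O1–C2 bond; the interflavan C4–C6 bond (Friedel–Crafts).
- Forward order: the upper chroman comes from (−)-epiafzelechin and is arylated at C4 with a para-differentiated phloroglucinol. The para oxygen is turned into the oxocarbenium precursor, the lower pyran ring is annulated last, then C4 is deoxygenated and all benzyl groups are removed.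
- Enabling feature: in the lower A-ring (C4a–C5–C6–C7–C8–C8a) the pyran oxygen O1 on C8a is para to the interflavan carbon C6, and the ring is 1,3,5-trioxygenated. Before annulation the two carbons ortho to that oxygen (future C4a and C8) are equivalent and strongly nucleophilic, so ring closure can only give the 4→6 isomer.
- Stereochemistry: upper C2/C3 from the chiral pool; upper C4 (β) by attack trans to the 3-O and 2-aryl groups; lower C2 by a chiral anion-binding catalyst acting on a planar oxocarbenium ion, on which both acetal epimers converge; lower C3 by the Z geometry of the enol silane and the endo (cis) mode of the annulation.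

Key step: step 11

Remark: (−)-epiafzelechin (2R,3R) is treated as a purchasable chiral-pool material.
Remark: the sense of induction in step 11 cannot be predicted with certainty; it is assumed to be fixed on a model acetal of 5, and the catalyst antipode that exposes the Si face of C2 of the oxocarbenium ion is used.

**Route**

Step 1
Reactants: 1 (−)-epiafzelechin
Product: 3 3,5,7,4'-tetra-O-benzyl-(−)-epiafzelechin, via 5,7,4'-tri-O-benzyl-(−)-epiafzelechin 2 (not isolated)
Conditions: BnBr (5 equiv), K2CO3, DMF, 0 °C→rt; then NaH, 0 °C→rt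
Reagents that add atoms: benzyl bromide, BrCc1ccccc1
Why: Williamson ether synthesis in which the three phenols are benzylated under carbonate conditions and the secondary 3-OH after deprotonation with NaH, without change at C2 or C3.

Step 2
Reactants: 3 3,5,7,4'-tetra-O-benzyl-(−)-epiafzelechin
Product: 4 (2R,3R,4S)-3,5,7-tris(benzyloxy)-2-[4-(benzyloxy)phenyl]-4-(2-ethoxyethoxy)chromane
Conditions: DDQ (2 equiv), 2-ethoxyethanol (5 equiv), CH2Cl2, rt
Reagents that add atoms: 2-ethoxyethanol, CCOCCO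
Why: Oxidative benzylic C–H functionalisation with DDQ, in which hydride is abstracted from C4 (activated by the 5,7-dialkoxy A-ring) and the alcohol adds trans to the 3-benzyloxy group (4β), a centre that is ionised again in step 4 so that its purity is immaterial.

Step 3
Reactants: 5 3,5-bis(benzyloxy)phenol
Product: 6 [3,5-bis(benzyloxy)phenoxy]triisopropylsilane
Conditions: TIPSCl, imidazole, DMF, rt
Reagents that add atoms: triisopropylsilyl chloride, CC(C)[Si](Cl)(C(C)C)C(C)C
Why: Standard silylation of a phenol, the bulky TIPS group being chosen to shield both ring carbons ortho to it in step 4.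

Step 4
Reactants: 4 (2R,3R,4S)-4-(2-ethoxyethoxy) flavan; 6 [3,5-bis(benzyloxy)phenoxy]triisopropylsilane
Product: 7 (2R,3R,4S)-3,5,7-tris(benzyloxy)-2-[4-(benzyloxy)phenyl]-4-{2,6-bis(benzyloxy)-4-[(triisopropylsilyl)oxy]phenyl}chromane
Conditions: 6 (3 equiv), TMSOTf (0.5 equiv), CH2Cl2, −78 °C; Et3N quench
Reagents that add atoms: none
Why: Lewis-acid-mediated Friedel–Crafts alkylation of an electron-rich arene by a C4-activated flavan, in which the planar C4 benzylic cation is attacked trans to the 3-benzyloxy and 2-aryl groups (4β, the usual 3,4-trans outcome for 2,3-cis flavans) by the arene carbon between the two benzyloxy groups and para to the silyloxy group, the excess of 6 suppressing double alkylation.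

Step 5
Reactants: 7 4β-aryl flavan TIPS ether
Product: 8 3,5-bis(benzyloxy)-4-{(2R,3R,4S)-3,5,7-tris(benzyloxy)-2-[4-(benzyloxy)phenyl]chroman-4-yl}phenol
Conditions: TBAF, AcOH, THF, 0 °C
Reagents that add atoms: none
Why: Fluoride-mediated cleavage of the aryl silyl ether under acetic acid buffering, which frees the para oxygen and unshields its two ortho carbons without touching a stereocentre.

Step 6
Reactants: 9 3,4-bis(benzyloxy)benzaldehyde
Product: 10 [3,4-bis(benzyloxy)phenyl](chloro)methyl pivalate (racemic)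
Conditions: PivCl, ZnCl2 (cat.), CH2Cl2, 0 °C→rt; volatiles removed, used crude
Reagents that add atoms: pivaloyl chloride, CC(C)(C)C(Cl)=O
Why: Lewis-acid-catalysed addition of an acyl chloride across an aldehyde carbonyl (α-chloroalkyl ester formation, as in the preparation of chloromethyl pivalate), giving a racemic reagent whose centre is not carried into the target.

Step 7
Reactants: 8 para-phenol; 10 [3,4-bis(benzyloxy)phenyl](chloro)methyl pivalate
Product: 11 {3,5-bis(benzyloxy)-4-[(2R,3R,4S)-3,5,7-tris(benzyloxy)-2-(4-benzyloxyphenyl)chroman-4-yl]phenoxy}[3,4-bis(benzyloxy)phenyl]methyl pivalate (both epimers at the acetal carbon)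
Conditions: NaH, THF/DMF, 0 °C; then 10 (1.5 equiv), 0 °C
Reagents that add atoms: none
Why: O-Alkylation of the unhindered phenoxide by the SN1-active α-chloro ester (acyloxyalkyl ether formation), in which the pivaloyl group resists acyl transfer and the new acetal centre arises as both epimers, which converge in step 11.

Step 8
Reactants: 12 3,4,5-tris(benzyloxy)benzoic acid
Product: 13 allyl 3,4,5-tris(benzyloxy)benzoate
Conditions: allyl bromide, K2CO3, DMF, rt
Reagents that add atoms: allyl bromide, C=CCBr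
Why: Carboxylate O-alkylation (SN2) to the allyl ester.

Step 9
Reactants: 13 allyl 3,4,5-tris(benzyloxy)benzoate
Product: 15 2-oxoethyl 3,4,5-tris(benzyloxy)benzoate, via secondary ozonide 14 (not isolated)
Conditions: O3, CH2Cl2, −78 °C (indicator end point); then Me2S, −78 °C→rt
Reagents that add atoms: ozone, [O-][O+]=O
Why: Ozonolysis of the terminal alkene with reductive work-up, the ester-deactivated arene and the benzyl ethers tolerating a titrated amount of ozone at −78 °C.

Step 10
Reactants: 15 2-oxoethyl 3,4,5-tris(benzyloxy)benzoate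
Product: 16 (Z)-2-[(tert-butyldimethylsilyl)oxy]ethenyl 3,4,5-tris(benzyloxy)benzoate
Conditions: TBSOTf, Et3N, CH2Cl2, 0 °C
Reagents that add atoms: tert-butyldimethylsilyl triflate, CC(C)(C)[Si](C)(C)OS(=O)(=O)C(F)(F)F
Why: Soft enolisation and O-silylation of the α-acyloxy aldehyde (silyl enol ether formation), which for α-oxygenated aldehydes should favour the Z (cis-dioxy) isomer, any E isomer being removed on deactivated silica.

Step 11
Reactants: 11 acyloxy acetal (both epimers); 16 (Z)-2-silyloxyvinyl gallate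
Product: 18 3,5,7,4'-tetra-O-benzyl-epiafzelechin-(4β→6)-[5,7,3',4'-tetra-O-benzyl-4α-(tert-butyldimethylsilyloxy)-epicatechin 3-O-(3,4,5-tri-O-benzylgallate)] (lower unit 2R,3S,4R and all-cis), via O-aryl oxocarbenium ion 17 (not isolated)
Conditions: 16 (2.5 equiv), chiral arylpyrrolidine squaramide (10 mol%), TBSOTf (20 mol%), 4 Å MS, TBME/CH2Cl2, −78 °C
Reagents that add atoms: none
Why: Proposed new method: the squaramide-bound silyl triflate silylates the pivalate carbonyl of 11 and ionises both acetal epimers to one planar (E)-O-aryl oxocarbenium ion 17 paired with the chiral squaramide·triflate anion, and the Z enol silane 16 then adds in an asynchronous formal [4+2] event in which its gallate-bearing carbon bonds to C2 and its silyloxy-bearing carbon (C4) bonds to the ring carbon ortho to the oxocarbenium oxygen, with loss of the arene proton. The closest known reaction types are the oxa-Povarov reaction of O-aryl oxocarbenium ions with alkenes and the enantioselective Mukaiyama-type addition of silyl enolates to acetal-derived oxocarbenium ions under anion-binding catalysis. The lower pyran ring closes as an inverse-electron-demand hetero-Diels–Alder closure, in stepwise terms a 6-exo-trig Friedel–Crafts attack of C4a on the C4 silyloxocarbenium carbon. C2 (R) is set by the catalyst, which has to expose the Si face of C2 in 17; C3 (the future 3R centre) follows from the Z geometry of 16 and the endo approach usual for Povarov-type additions (Si face of C3, like topicity), which puts the 2-aryl and 3-galloyloxy groups cis; C4 (silyloxy, expected cis as well) is a helper centre that is removed in step 12. Regioselectivity on the alkene is secured by the silyloxy group being a far stronger donor than the acyloxy group, chemoselective ionisation by pivalate being the only Lewis-basic and non-stabilising group on the acetal carbon, and regioselectivity on the arene by the two carbons ortho to the oxocarbenium oxygen being interchanged by rotation about the C4–aryl bond, so that either closure gives the same 4→6-linked product.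

Step 12
Reactants: 18 4α-silyloxy annulation product
Product: 19 3,5,7,4'-tetra-O-benzyl-epiafzelechin-(4β→6)-5,7,3',4'-tetra-O-benzyl-epicatechin 3-O-(3,4,5-tri-O-benzylgallate)
Conditions: Et3SiH (5 equiv), TMSOTf (0.2 equiv), CH2Cl2, −78→−40 °C
Reagents that add atoms: none
Why: Ionic hydrogenation (SN1-type reductive cleavage) of the C4 silyl ether, which is benzylic to a ring carrying three oxygens ortho and para to it, removing the helper oxygen and its stereocentre while C2, C3, the ester and the interflavan bond stay untouched.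

Step 13
Reactants: 19 per-O-benzyl dimer gallate
Product: 20 epiafzelechin-(4β→6)-epicatechin 3-O-gallate (CNP0210310.1)
Conditions: H2 (1 atm), 20% Pd(OH)2/C, THF/MeOH/H2O, rt
Reagents that add atoms: none
Why: Hydrogenolysis of all eleven benzyl ethers over Pearlman's catalyst under neutral conditions, which leaves the gallate ester, the interflavan bond and the five stereocentres untouched.

**Compound list**

1 | (−)-epiafzelechin, (2R,3R)-2-(4-hydroxyphenyl)chromane-3,5,7-triol | O[C@@H]1Cc2c(O)cc(O)cc2O[C@@H]1c1ccc(O)cc1 | starting material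
2 | 5,7,4'-tri-O-benzyl-(−)-epiafzelechin (2R,3R; not isolated) | O[C@@H]1Cc2c(OCc3ccccc3)cc(OCc3ccccc3)cc2O[C@@H]1c1ccc(OCc2ccccc2)cc1 | intermediate
3 | 3,5,7,4'-tetra-O-benzyl-(−)-epiafzelechin (2R,3R) | c1ccccc1CO[C@@H]1Cc2c(OCc3ccccc3)cc(OCc3ccccc3)cc2O[C@@H]1c1ccc(OCc2ccccc2)cc1 | intermediate
4 | (2R,3R,4S)-3,5,7-tris(benzyloxy)-2-[4-(benzyloxy)phenyl]-4-(2-ethoxyethoxy)chromane (4β-alkoxy, 3,4-trans) | CCOCCO[C@H]1c2c(OCc3ccccc3)cc(OCc3ccccc3)cc2O[C@H](c2ccc(OCc3ccccc3)cc2)[C@@H]1OCc1ccccc1 | intermediate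
5 | 3,5-bis(benzyloxy)phenol | Oc1cc(OCc2ccccc2)cc(OCc2ccccc2)c1 | starting material
6 | [3,5-bis(benzyloxy)phenoxy]triisopropylsilane | CC(C)[Si](C(C)C)(C(C)C)Oc1cc(OCc2ccccc2)cc(OCc2ccccc2)c1 | intermediate
7 | (2R,3R,4S)-3,5,7-tris(benzyloxy)-2-[4-(benzyloxy)phenyl]-4-{2,6-bis(benzyloxy)-4-[(triisopropylsilyl)oxy]phenyl}chromane (4β-aryl) | CC(C)[Si](C(C)C)(C(C)C)Oc1cc(OCc2ccccc2)c([C@H]2c3c(OCc4ccccc4)cc(OCc4ccccc4)cc3O[C@H](c3ccc(OCc4ccccc4)cc3)[C@@H]2OCc2ccccc2)c(OCc2ccccc2)c1 | intermediate
8 | 3,5-bis(benzyloxy)-4-{(2R,3R,4S)-3,5,7-tris(benzyloxy)-2-[4-(benzyloxy)phenyl]chroman-4-yl}phenol | Oc1cc(OCc2ccccc2)c([C@H]2c3c(OCc4ccccc4)cc(OCc4ccccc4)cc3O[C@H](c3ccc(OCc4ccccc4)cc3)[C@@H]2OCc2ccccc2)c(OCc2ccccc2)c1 | intermediate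
9 | 3,4-bis(benzyloxy)benzaldehyde | O=Cc1ccc(OCc2ccccc2)c(OCc2ccccc2)c1 | starting material
10 | [3,4-bis(benzyloxy)phenyl](chloro)methyl pivalate (racemic) | CC(C)(C)C(=O)OC(Cl)c1ccc(OCc2ccccc2)c(OCc2ccccc2)c1 | intermediate
11 | {3,5-bis(benzyloxy)-4-[(2R,3R,4S)-3,5,7-tris(benzyloxy)-2-(4-benzyloxyphenyl)chroman-4-yl]phenoxy}[3,4-bis(benzyloxy)phenyl]methyl pivalate (both acetal epimers) | CC(C)(C)C(=O)OC(Oc1cc(OCc2ccccc2)c([C@H]2c3c(OCc4ccccc4)cc(OCc4ccccc4)cc3O[C@H](c3ccc(OCc4ccccc4)cc3)[C@@H]2OCc2ccccc2)c(OCc2ccccc2)c1)c1ccc(OCc2ccccc2)c(OCc2ccccc2)c1 | intermediate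
12 | 3,4,5-tris(benzyloxy)benzoic acid | OC(=O)c1cc(OCc2ccccc2)c(OCc2ccccc2)c(OCc2ccccc2)c1 | starting material
13 | allyl 3,4,5-tris(benzyloxy)benzoate | C=CCOC(=O)c1cc(OCc2ccccc2)c(OCc2ccccc2)c(OCc2ccccc2)c1 | intermediate
14 | (1,2,4-trioxolan-3-yl)methyl 3,4,5-tris(benzyloxy)benzoate (secondary ozonide; not isolated) | O=C(OCC1OCOO1)c1cc(OCc2ccccc2)c(OCc2ccccc2)c(OCc2ccccc2)c1 | intermediate
15 | 2-oxoethyl 3,4,5-tris(benzyloxy)benzoate | O=CCOC(=O)c1cc(OCc2ccccc2)c(OCc2ccccc2)c(OCc2ccccc2)c1 | intermediate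
16 | (Z)-2-[(tert-butyldimethylsilyl)oxy]ethenyl 3,4,5-tris(benzyloxy)benzoate | CC(C)(C)[Si](C)(C)O/C=C\OC(=O)c1cc(OCc2ccccc2)c(OCc2ccccc2)c(OCc2ccccc2)c1 | intermediate
17 | (E)-O-aryl oxocarbenium ion from 11 by loss of pivalate (not isolated) | C(/c1ccc(OCc2ccccc2)c(OCc2ccccc2)c1)=[O+]\c1cc(OCc2ccccc2)c([C@H]2c3c(OCc4ccccc4)cc(OCc4ccccc4)cc3O[C@H](c3ccc(OCc4ccccc4)cc3)[C@@H]2OCc2ccccc2)c(OCc2ccccc2)c1 | intermediate
18 | per-O-benzyl epiafzelechin-(4β→6)-[4α-(tert-butyldimethylsilyloxy)-epicatechin 3-O-gallate]; upper 2R,3R,4R; lower 2R,3S,4R, 2,3,4-all-cis | O=C(O[C@@H]1[C@H](O[Si](C)(C)C(C)(C)C)c2c(cc(OCc3ccccc3)c([C@H]3c4c(OCc5ccccc5)cc(OCc5ccccc5)cc4O[C@H](c4ccc(OCc5ccccc5)cc4)[C@@H]3OCc3ccccc3)c2OCc2ccccc2)O[C@@H]1c1ccc(OCc2ccccc2)c(OCc2ccccc2)c1)c1cc(OCc2ccccc2)c(OCc2ccccc2)c(OCc2ccccc2)c1 | intermediate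
19 | 3,5,7,4'-tetra-O-benzyl-epiafzelechin-(4β→6)-5,7,3',4'-tetra-O-benzyl-epicatechin 3-O-(3,4,5-tri-O-benzylgallate); upper 2R,3R,4R; lower 2R,3R | O=C(O[C@@H]1Cc2c(cc(OCc3ccccc3)c([C@H]3c4c(OCc5ccccc5)cc(OCc5ccccc5)cc4O[C@H](c4ccc(OCc5ccccc5)cc4)[C@@H]3OCc3ccccc3)c2OCc2ccccc2)O[C@@H]1c1ccc(OCc2ccccc2)c(OCc2ccccc2)c1)c1cc(OCc2ccccc2)c(OCc2ccccc2)c(OCc2ccccc2)c1 | intermediate
20 | epiafzelechin-(4β→6)-epicatechin 3-O-gallate; upper 2R,3R,4S; lower 2R,3R | O=C(O[C@@H]1Cc2c(cc(O)c([C@H]3c4c(O)cc(O)cc4O[C@H](c4ccc(O)cc4)[C@@H]3O)c2O)O[C@@H]1c1ccc(O)c(O)c1)c1cc(O)c(O)c(O)c1 | target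

**Step count and risks**

Total steps: 13. Longest linear sequence: 8 steps (1, 2, 4, 5, 7, 11, 12, 13).

Step 11 (Proposed new method). What may go wrong: insufficient facial control by the catalyst over a very large ion pair, poor cis/trans selectivity in the C2–C3 bond formation, intermolecular Friedel–Crafts capture of the oxocarbenium ion by the upper A-ring, or renewed ionisation of the C4 silyl ether under the reaction conditions. The fallback uses known chemistry and sets out from 4. Commercial (−)-epicatechin would be benzylated at its four phenols (BnBr, K2CO3, DMF) to 5,7,3',4'-tetra-O-benzyl-(−)-epicatechin F1. Bromination at C8 (NBS, CH2Cl2, −78 °C) would give 8-bromo-5,7,3',4'-tetra-O-benzyl-(−)-epicatechin F2, and Steglich esterification with acid 12 (EDC, DMAP) would give its 3-O-(3,4,5-tri-O-benzylgallate) F3. TMSOTf-mediated coupling of 4 with F3, in which the blocked C8 leaves only C6 free and attack occurs trans to the 3-benzyloxy group, should give the 8-bromo analogue of 19, F4. Hydrogenolysis over Pd(OH)2/C with Et3N would remove the bromine and all benzyl groups, and the fallback comes back to the route at 20.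

Step 4. What may go wrong: attack of the C4 cation at a carbon ortho to the silyloxy group, giving the regioisomeric aryl adduct, or double alkylation of the arene. The fallback sets out from 4. Coupling with an excess of phloroglucinol (TMSOTf or BF3·OEt2, THF/CH2Cl2), whose three ring positions are equivalent, should give (2R,3R,4S)-3,5,7-tris(benzyloxy)-2-[4-(benzyloxy)phenyl]-4-(2,4,6-trihydroxyphenyl)chromane F5. Selective silylation of the unhindered para hydroxyl (TIPSCl, imidazole, DMF, −20 °C) would give the mono-TIPS ether F6. Benzylation of the two hindered ortho hydroxyls (BnBr, K2CO3, DMF) comes back to the route at 7.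

Step 7. What may go wrong: acyl transfer from the chloro ester to the phenoxide, C-alkylation of the phloroglucinol-type phenoxide, or hydrolysis of the acyloxy acetal on isolation. The fallback sets out from 8 and stores the acetal carbon as a robust O,S-acetal. Commercial 3,4-bis(benzyloxy)benzyl chloride and sodium thiophenolate would give 3,4-bis(benzyloxy)benzyl phenyl sulfide F7. Chlorination with NCS would give [3,4-bis(benzyloxy)phenyl](chloro)methyl phenyl sulfide F8. Alkylation of the sodium salt of 8 with F8 would give the O-aryl S-phenyl acetal F9, which should survive chromatography. Exchange of the thio group for pivalate (NIS, pivalic acid, CH2Cl2, −40 °C, as in the conversion of thioglycosides into glycosyl esters) immediately before use comes back to the route at 11.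

**Further compounds**

F1 | step 11 | 5,7,3',4'-tetra-O-benzyl-(−)-epicatechin | O[C@@H]1Cc2c(OCc3ccccc3)cc(OCc3ccccc3)cc2O[C@@H]1c1ccc(OCc2ccccc2)c(OCc2ccccc2)c1
F2 | step 11 | 8-bromo-5,7,3',4'-tetra-O-benzyl-(−)-epicatechin | O[C@@H]1Cc2c(OCc3ccccc3)cc(OCc3ccccc3)c(Br)c2O[C@@H]1c1ccc(OCc2ccccc2)c(OCc2ccccc2)c1
F3 | step 11 | 8-bromo-5,7,3',4'-tetra-O-benzyl-(−)-epicatechin 3-O-(3,4,5-tri-O-benzylgallate) | O=C(O[C@@H]1Cc2c(OCc3ccccc3)cc(OCc3ccccc3)c(Br)c2O[C@@H]1c1ccc(OCc2ccccc2)c(OCc2ccccc2)c1)c1cc(OCc2ccccc2)c(OCc2ccccc2)c(OCc2ccccc2)c1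
F4 | step 11 | 8-bromo analogue of 19 (bromine at C8 of the lower unit) | O=C(O[C@@H]1Cc2c(c(Br)c(OCc3ccccc3)c([C@H]3c4c(OCc5ccccc5)cc(OCc5ccccc5)cc4O[C@H](c4ccc(OCc5ccccc5)cc4)[C@@H]3OCc3ccccc3)c2OCc2ccccc2)O[C@@H]1c1ccc(OCc2ccccc2)c(OCc2ccccc2)c1)c1cc(OCc2ccccc2)c(OCc2ccccc2)c(OCc2ccccc2)c1
F5 | step 4 | (2R,3R,4S)-3,5,7-tris(benzyloxy)-2-[4-(benzyloxy)phenyl]-4-(2,4,6-trihydroxyphenyl)chromane | Oc1cc(O)c([C@H]2c3c(OCc4ccccc4)cc(OCc4ccccc4)cc3O[C@H](c3ccc(OCc4ccccc4)cc3)[C@@H]2OCc2ccccc2)c(O)c1
F6 | step 4 | (2R,3R,4S)-3,5,7-tris(benzyloxy)-2-[4-(benzyloxy)phenyl]-4-{2,6-dihydroxy-4-[(triisopropylsilyl)oxy]phenyl}chromane | CC(C)[Si](C(C)C)(C(C)C)Oc1cc(O)c([C@H]2c3c(OCc4ccccc4)cc(OCc4ccccc4)cc3O[C@H](c3ccc(OCc4ccccc4)cc3)[C@@H]2OCc2ccccc2)c(O)c1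
F7 | step 7 | 3,4-bis(benzyloxy)benzyl phenyl sulfide | c1ccccc1SCc1ccc(OCc2ccccc2)c(OCc2ccccc2)c1
F8 | step 7 | [3,4-bis(benzyloxy)phenyl](chloro)methyl phenyl sulfide (racemic) | ClC(Sc1ccccc1)c1ccc(OCc2ccccc2)c(OCc2ccccc2)c1
F9 | step 7 | O-aryl S-phenyl acetal of 8 with 3,4-bis(benzyloxy)benzaldehyde (both epimers) | c1ccccc1SC(Oc1cc(OCc2ccccc2)c([C@H]2c3c(OCc4ccccc4)cc(OCc4ccccc4)cc3O[C@H](c3ccc(OCc4ccccc4)cc3)[C@@H]2OCc2ccccc2)c(OCc2ccccc2)c1)c1ccc(OCc2ccccc2)c(OCc2ccccc2)c1
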